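## Analysis of the target

Target 29 is a daucane ester: a cyclopentane (C1–C5) trans-fused along C1–C5 to a cycloheptane (C1, C5–C10). C1 is the methyl-bearing fusion carbon, C4 the isopropyl carbinol, C6 the carbon carrying the 4-hydroxybenzoate, C8 the methyl carbinol and C9 the secondary carbinol; α is the face of H-5, β that of the C1 methyl. There are six stereocentres: C1 (R, quaternary, methyl β), C4 (R, OH β, isopropyl α), C5 (S, H α), C6 (S, acyloxy α), C8 (S, OH β, methyl α) and C9 (S, OH α). C1, C4, C5 and C6 form one contiguous block, with O-4 and O-6 1,3-trans across C5, whereas the trans-diol at C8/C9 sits on the far side of the seven-membered ring and can only be controlled through the ring conformation. In the cycloheptane chair the C1 methyl (β) and H-5 (α) are axial, the C6 ester is equatorial, and the C1 methyl is 1,3 to C9, which decides the face on which reagents reach C8/C9. Sensitive groups are the aryl ester beside the free tertiary 4-hydroxyl (hydrolysis, acyl migration), two tertiary alcohols (elimination in strong acid) and the phenol, which is carried as a benzyl ether. The difficulty is a quaternary C1 next to a fully substituted C4 in a trans-fused 5–7 system, and closing the seven-membered ring. The strategy rests on three chains on C1: C2–C3–C4, where C4 becomes a carbinol radical once an attached carboxyl is lost; C5=C6 as an enol ester whose oxygen is already the ester oxygen; and C10–C9(=O)–C8(CH3)=C7, an isopropenyl ketone. Bonds C4–C5 and C6–C7 then fold acid 22 into both rings.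

## Retrosynthetic reasoning

29 ⇒ 28. The phenol O–benzyl bond is cut last. A free phenol would not survive acylation, the photocatalyst or the peracid, and hydrogenolysis touches nothing else once the alkene is gone.

28 ⇒ 27 ⇒ 26. The C8–O bond is cut with inversion and both oxygens are traced to the α-epoxide 27 of alkene 26. A peracid should reach C8=C9 anti to the axial C1 methyl (α face); water then opens the protonated epoxide at tertiary C8 from the β face, giving 8β-OH and 9α-OH. Hydroxylating C8 through the enol ether of ketone 23 and then reducing C9 under hydroxyl direction was weighed; the same facial bias would put O-8 on the α face, so that sequence is kept only as the complementary option.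

26 ⇒ 25 ⇒ 23. The alkene is traced to the C9 ketone through the more substituted enol triflate 25. This needs enolisation toward C8 rather than the neopentyl C10, which soft enolisation should provide.

23 ⇒ 22. Bonds C4–C5 and C6–C7 are cut together. Decarboxylation of the α-hydroxy acid gives the C4 radical, the enol ester relays it to C6, and the enone terminates it. Cutting here delivers the C4 carbinol, the C6 ester and the C9 carbonyl in one operation from an acyclic precursor whose only stereocentre is C1. The forward step must control C5 against C1, then C4 and C6.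

22 ⇒ 21 ⇒ 19 + 20. The acid is masked as a tert-butyl ester, removable by acid without touching enol ester or enone. The enol ester is cut at its acyl–oxygen bond to aldehyde 19 and acid chloride 20; the bulk at C1 should enforce the E geometry.

19 ⇒ 18 ⇒ 15 + 16 ⇒ 13. The C6 aldehyde and the C9 isopropenyl ketone are the two ends of a cleaved 1,2-diol, so the C6–C9 bond is reconnected to give cyclopentane 18. This traces to the α-silyloxy ketone 15 plus Grignard reagent 16, and to ketone 13 by oxidation at the α-carbon remote from the quaternary centre. A ring differentiates the two CH2–C(O) arms on C1 without protecting groups.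

13 ⇒ 12 ⇒ 8 + 10 (10 ⇐ 9). The C3–C4 bond is cut to the organomagnesium derived from bromide 8 and keto ester 10, which brings C4 with its hydroxyl, isopropyl and carboxyl in one addition. The ring ketone has to be a ketal at this stage.

8 ⇒ 7 ⇒ 5 ⇒ 4 ⇒ 3 ⇒ 1 + 2. The two-carbon arm C2–C3 is a vinyl group. C1 is set by catalytic asymmetric conjugate addition of a silyl-substituted vinyl nucleophile made from 2 to enone 1, followed by removal of silicon.

## Alternatives that were turned down

Alternative 1: The C1–C10 bond is disconnected by a Claisen rearrangement. The substrate is the allyl vinyl ether A1, a 2-methylideneoxolane carrying the methylcyclopentenyl ketal on its other α-carbon. On heating it would form C1–C10, break C6–O and give the bicyclic cycloheptenone A2 (quaternary C1, C5=C6, C9 ketone, C4 ketal).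
- For: a thermal pericyclic step with predictable transfer of chirality from the ether carbon to C1; a later syn hydroboration of C5=C6 from the α face would set H-5 and O-6 together.
- Against: the rearrangement expels the C6 oxygen. A2 also lacks the isopropyl carbinol, the C8 methyl and both C8/C9 oxygens, so at least eight to ten separately controlled steps follow, including regioselective methylation at C8 rather than C10.
- Comparison: it is stronger in certainty of ring formation and of the C1/C5 relationship. The chosen route offers the C4, C6 and C9 oxidation levels and the ester itself directly from the ring-forming step.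

Alternative 2: The C5–C1 and C9–C10 bonds are disconnected by an oxidopyrylium–alkene (5+2) cycloaddition. Acetoxypyranone A3 (from an Achmatowicz rearrangement of a furyl carbinol) would lose acetate with an amine base, and the oxidopyrylium would add across the tethered 1,1-disubstituted alkene to give the oxygen-bridged hydroazulenone A4.
- For: both rings and the quaternary C1 form in one well-precedented step; C4 is set beforehand by ordinary asymmetric synthesis; C9 arrives oxygenated; C6 is a ketone and C7=C8 a methyl enone ready for C8 oxygenation.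
- Against: the bridge puts oxygen on C5, where the target has hydrogen. The C5–O bond must be cleaved reductively and H-5 set afterwards, C6 must be reduced selectively, O-6 and O-9 must be told apart for acylation, and O-8 is still missing.
- Comparison: this is the strongest rival, and it is stronger exactly where the chosen route is weakest (C4 configuration, certainty of bicyclisation). The chosen route offers C5–H and the C6 ester directly, oxygens at C6 and C9 differentiated from the start, and no bridge-cleaving redox steps.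

Alternative 3: The C5–C1 and C5–C6 bonds are disconnected by a Buchner reaction. Diazoketone A5 would give a carbene at C5 under dirhodium tetracarboxylate catalysis; addition to the ipso–ortho bond of the tolyl ring, norcaradiene opening and base-mediated isomerisation would give the dihydroazulenone A6.
- For: the shortest route to the bicyclic carbon framework, from a cheap arene, with the C8 methyl and a C4 carbonyl in place.
- Against: A6 is flat and achiral, with no C1 methyl, no isopropyl and none of the six stereocentres. The quaternary methyl would need an enantioselective conjugate addition to a cross-conjugated trienone with 1,4/1,6/1,8 ambiguity, followed by regio- and stereoselective oxygenation of a polyene.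
- Comparison: it is stronger only in brevity and certainty of the ring-forming step. The chosen route puts stereocentres and oxidation pattern into the ring-forming step.

Key step: step 14

Remark: keto ester 10 is made in step 6 because its commercial supply is uncertain; acid chloride 20 is taken as a commercial reagent.
Remark: C4 in 12–22 and C6 in 15, 17 and 18 are deliberately carried as epimer mixtures, because both become planar later. Ketone 23 is drawn as its 8α-methyl epimer, but both C8 epimers enter step 15.

## Route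

Step 1
Reactants: 1 3-methylcyclopent-2-en-1-one; 2 ethynyl(trimethyl)silane
Product: 3 (3S)-3-methyl-3-[1-(trimethylsilyl)ethenyl]cyclopentan-1-one
Conditions: 2, i-Bu2AlH, hexanes, 55 °C; then 1, Cu(OTf)2 (5 mol %), chiral sulfonate-bearing imidazolinium salt (NHC precursor, 5 mol %), THF, −30 °C; aqueous work-up
Reagents that add atoms: none
Why: Copper-catalysed asymmetric conjugate addition of an alkenylaluminium reagent (from hydroalumination of 2) to a β-substituted cyclic enone; the chiral NHC–copper complex selects the enone face and sets the quaternary centre (future C1), the ligand enantiomer being chosen to give the S ketone.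

Step 2
Reactants: 3 (3S)-3-methyl-3-[1-(trimethylsilyl)ethenyl]cyclopentan-1-one
Product: 4 (3S)-3-ethenyl-3-methylcyclopentan-1-one
Conditions: CF3CO2H, CH2Cl2, 0 °C to rt; aqueous work-up
Reagents that add atoms: none
Why: Protodesilylation of a vinylsilane: ipso protonation gives a β-silyl cation that loses silicon, leaving the vinyl group; the quaternary centre is not involved.

Step 3
Reactants: 4 (3S)-3-ethenyl-3-methylcyclopentan-1-one
Product: 5 (7S)-7-ethenyl-7-methyl-1,4-dioxaspiro[4.4]nonane
Conditions: HOCH2CH2OH, p-TsOH·H2O (cat.), benzene, reflux, Dean–Stark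
Reagents that add atoms: ethane-1,2-diol, OCCO
Why: Acid-catalysed ketalisation; the ketone must be masked for the hydroboration and the Grignard step.

Step 4
Reactants: 5 (7S)-7-ethenyl-7-methyl-1,4-dioxaspiro[4.4]nonane
Product: 7 2-[(7R)-7-methyl-1,4-dioxaspiro[4.4]nonan-7-yl]ethan-1-ol, via alkylborane 6 (not isolated)
Conditions: 9-BBN, THF, 0 °C to 40 °C; then NaOH, H2O2, 0 °C
Reagents that add atoms: hydrogen peroxide, OO
Why: Anti-Markovnikov hydroboration–oxidation; the bulky borane adds to the terminal carbon of the vinyl group on the quaternary centre (the descriptor changes by priority only).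

Step 5
Reactants: 7 2-[(7R)-7-methyl-1,4-dioxaspiro[4.4]nonan-7-yl]ethan-1-ol
Product: 8 (7S)-7-(2-bromoethyl)-7-methyl-1,4-dioxaspiro[4.4]nonane
Conditions: CBr4, PPh3, imidazole, CH2Cl2, 0 °C
Reagents that add atoms: tetrabromomethane, BrC(Br)(Br)Br
Why: Appel bromination, SN2 at the primary carbon; imidazole buffers the acid so the ketal survives.

Step 6
Reactants: 9 3-methyl-2-oxobutanoic acid
Product: 10 tert-butyl 3-methyl-2-oxobutanoate
Conditions: tert-butyl 2,2,2-trichloroacetimidate, BF3·OEt2 (cat.), CH2Cl2–cyclohexane, rt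
Reagents that add atoms: tert-butyl 2,2,2-trichloroacetimidate, CC(C)(C)OC(=N)C(Cl)(Cl)Cl
Why: Acid-catalysed tert-butylation of a carboxylic acid by an imidate; the tert-butyl ester is chosen because it resists the later organomagnesium steps and is removed by acid in step 13.

Step 7
Reactants: 8 (7S)-7-(2-bromoethyl)-7-methyl-1,4-dioxaspiro[4.4]nonane; 10 tert-butyl 3-methyl-2-oxobutanoate
Product: 12 tert-butyl 2-hydroxy-4-[(7S)-7-methyl-1,4-dioxaspiro[4.4]nonan-7-yl]-2-(propan-2-yl)butanoate, via Grignard reagent 11 (not isolated)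
Conditions: Mg, THF, 40 °C; then added to 10, THF, −78 °C; aq. NH4Cl
Reagents that add atoms: none
Why: Grignard addition to the ketone carbonyl of an α-keto ester, which is far more electrophilic than the hindered tert-butyl ester; it forms C3–C4 and installs hydroxyl, isopropyl and carboxyl on C4, whose configuration is irrelevant because C4 becomes a radical in step 14.

Step 8
Reactants: 12 tert-butyl 2-hydroxy-4-[(7S)-7-methyl-1,4-dioxaspiro[4.4]nonan-7-yl]-2-(propan-2-yl)butanoate
Product: 13 tert-butyl 2-hydroxy-4-[(1S)-1-methyl-3-oxocyclopentyl]-2-(propan-2-yl)butanoate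
Conditions: 1 M aq. HCl, THF, 0 °C to rt
Reagents that add atoms: water, O
Why: Acid hydrolysis of the dioxolane; dilute aqueous acid leaves the tert-butyl ester and the tertiary alcohol (deactivated by the adjacent ester) intact.

Step 9
Reactants: 13 tert-butyl 2-hydroxy-4-[(1S)-1-methyl-3-oxocyclopentyl]-2-(propan-2-yl)butanoate
Product: 15 tert-butyl 4-{(1S)-1-methyl-3-oxo-4-[(trimethylsilyl)oxy]cyclopentyl}-2-(propan-2-yl)-2-[(trimethylsilyl)oxy]butanoate, via bis-silyl enol ether 14 (not isolated)
Conditions: LiN(iPr)2 (2.2 equiv), THF, −78 °C; Me3SiCl; pentane, filtration; then mCPBA, NaHCO3, CH2Cl2, −20 °C to 0 °C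
Reagents that add atoms: chlorotrimethylsilane, C[Si](C)(C)Cl; 3-chloroperbenzoic acid, OOC(=O)c1cccc(Cl)c1
Why: Kinetic deprotonation at the α-carbon remote from the quaternary centre, then Rubottom oxidation, places oxygen on the future C6; keeping it silylated prevents the ketol from tautomerising, which would exchange the two arms on C1 and erode its configuration.

Step 10
Reactants: 15 tert-butyl 4-{(1S)-1-methyl-3-oxo-4-[(trimethylsilyl)oxy]cyclopentyl}-2-(propan-2-yl)-2-[(trimethylsilyl)oxy]butanoate; 16 bromo(prop-1-en-2-yl)magnesium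
Product: 18 tert-butyl 4-[(1S)-3,4-dihydroxy-1-methyl-3-(prop-1-en-2-yl)cyclopentyl]-2-hydroxy-2-(propan-2-yl)butanoate, via magnesium alkoxide 17 (not isolated)
Conditions: 16 (2.5 equiv), THF, −78 °C to −20 °C; aq. NH4Cl; then Bu4NF, THF, 0 °C
Reagents that add atoms: none
Why: 1,2-Addition of an alkenyl Grignard reagent to the ring ketone; the tert-butyl ester on a fully substituted silyloxy carbon is inert at low temperature, and fluoride then frees the 1,2-diol.

Step 11
Reactants: 18 tert-butyl 4-[(1S)-3,4-dihydroxy-1-methyl-3-(prop-1-en-2-yl)cyclopentyl]-2-hydroxy-2-(propan-2-yl)butanoate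
Product: 19 tert-butyl (5S)-2-hydroxy-5,8-dimethyl-7-oxo-5-(2-oxoethyl)-2-(propan-2-yl)non-8-enoate
Conditions: Pb(OAc)4, K2CO3, CH2Cl2, −20 °C to 0 °C; used at once
Reagents that add atoms: none
Why: Criegee glycol cleavage of the C6–C9 bond unveils the isopropenyl ketone and the C6 aldehyde together; the isolated α-hydroxy ester is not a substrate for the oxidant.

Step 12
Reactants: 19 tert-butyl (5S)-2-hydroxy-5,8-dimethyl-7-oxo-5-(2-oxoethyl)-2-(propan-2-yl)non-8-enoate; 20 4-(benzyloxy)benzoyl chloride
Product: 21 tert-butyl (5R)-5-[(E)-2-{[4-(benzyloxy)benzoyl]oxy}ethenyl]-2-hydroxy-5,8-dimethyl-7-oxo-2-(propan-2-yl)non-8-enoate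
Conditions: 20, Et3N, DMAP (cat.), CH2Cl2, 0 °C to rt
Reagents that add atoms: none
Why: O-Acylation of the aldehyde enolate (enol ester formation); the quaternary substituent on C5 should force the acyloxy group trans (E), the α-methyl enone cannot enter Morita–Baylis–Hillman chemistry with DMAP, and the hindered tertiary hydroxyl is not acylated.

Step 13
Reactants: 21 tert-butyl (5R)-5-[(E)-2-{[4-(benzyloxy)benzoyl]oxy}ethenyl]-2-hydroxy-5,8-dimethyl-7-oxo-2-(propan-2-yl)non-8-enoate
Product: 22 (5R)-5-[(E)-2-{[4-(benzyloxy)benzoyl]oxy}ethenyl]-2-hydroxy-5,8-dimethyl-7-oxo-2-(propan-2-yl)non-8-enoic acid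
Conditions: CF3CO2H–CH2Cl2 (1:3), 0 °C to rt
Reagents that add atoms: none
Why: Acidolysis of the tert-butyl ester with loss of isobutene; enol ester, enone, benzyl ether and the ester-deactivated tertiary alcohol should tolerate the acid.

Step 14
Reactants: 22 (5R)-5-[(E)-2-{[4-(benzyloxy)benzoyl]oxy}ethenyl]-2-hydroxy-5,8-dimethyl-7-oxo-2-(propan-2-yl)non-8-enoic acid
Product: 23 (3R,3aS,4S,6R,8aR)-3-hydroxy-6,8a-dimethyl-7-oxo-3-(propan-2-yl)decahydroazulen-4-yl 4-(benzyloxy)benzoate
Conditions: [Ir(dF(CF3)ppy)2(dtbbpy)]PF6 (2 mol %), K2HPO4 (1.2 equiv), degassed DMF (2 mM), blue LEDs (450 nm), 25 °C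
Reagents that add atoms: none
Why: Proposed new method: the excited iridium complex oxidises the carboxylate of 22, CO2 is lost, the tertiary α-hydroxyalkyl radical at C4 closes the cyclopentane by 5-exo-trig attack on C5 of the enol ester, the resulting α-acyloxy radical at C6 closes the cycloheptane by 7-endo-trig attack on the unsubstituted terminus C7 of the isopropenyl ketone, and the α-keto radical at C8 is reduced by the reduced photocatalyst to an enolate that the next molecule of acid protonates. The closest known reaction types are photoredox decarboxylation of α-oxy acids with Giese addition and tin-mediated 7-endo radical cyclisations onto enones; joining them through an enol ester is the new element. C5 is set against C1 in a chair-like 5-exo transition state with the larger CH2C(=O) chain on C1 pseudo-equatorial, so C6 ends up trans to C10 (trans fusion); only the modest size difference between CH3 and CH2COR secures this. C4 is set in the same closure: the isopropyl group should avoid the C6–O substituent and sit on the side of H-5, and a hydrogen bond from the free 4-OH to the ester oxygen favours hydroxyl cis to C6, which is why the hydroxyl is left unprotected. In the second closure the forming C6–C7 bond lies anti to C4, and the acyloxy group eclipses H-5 rather than the quaternary C1, which makes it equatorial and α. C8 is formed as an epimer mixture and is erased in step 15. The step needs the 5-exo closure to outrun intermolecular Giese addition (hence high dilution), 7-endo to beat 6-exo attack at the substituted C8 (secured by the polarity and substitution of the acceptor), and the enol ester to survive the base (hence K2HPO4).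

Step 15
Reactants: 23 (3R,3aS,4S,6R,8aR)-3-hydroxy-6,8a-dimethyl-7-oxo-3-(propan-2-yl)decahydroazulen-4-yl 4-(benzyloxy)benzoate
Product: 25 (3R,3aS,4S,8aR)-3-hydroxy-6,8a-dimethyl-3-(propan-2-yl)-7-[(trifluoromethanesulfonyl)oxy]-1,2,3,3a,4,5,8,8a-octahydroazulen-4-yl 4-(benzyloxy)benzoate, via silyl enol ether 24 (not isolated)
Conditions: Me3SiOTf, Et3N, CH2Cl2, 0 °C to rt; pentane, filtration; then CsF, PhNTf2, DME, rt; aqueous work-up
Reagents that add atoms: N-phenylbis(trifluoromethanesulfonimide), O=S(=O)(N(c1ccccc1)S(=O)(=O)C(F)(F)F)C(F)(F)F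
Why: Soft enolisation should give the more substituted C8=C9 silyl enol ether because C10 is neopentyl; fluoride then releases that enolate regiospecifically and the triflimide traps it on oxygen. Any O-4 silyl ether that survives is removed by the acid of step 18.

Step 16
Reactants: 25 (3R,3aS,4S,8aR)-3-hydroxy-6,8a-dimethyl-3-(propan-2-yl)-7-[(trifluoromethanesulfonyl)oxy]-1,2,3,3a,4,5,8,8a-octahydroazulen-4-yl 4-(benzyloxy)benzoate
Product: 26 (3R,3aS,4S,8aR)-3-hydroxy-6,8a-dimethyl-3-(propan-2-yl)-1,2,3,3a,4,5,8,8a-octahydroazulen-4-yl 4-(benzyloxy)benzoate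
Conditions: Pd(OAc)2 (5 mol %), PPh3, HCO2H, n-Bu3N, DMF, 60 °C
Reagents that add atoms: none
Why: Palladium-catalysed formate reduction of an enol triflate (oxidative addition, formate decarboxylation, reductive elimination) gives the trisubstituted C8=C9 alkene.

Step 17
Reactants: 26 (3R,3aS,4S,8aR)-3-hydroxy-6,8a-dimethyl-3-(propan-2-yl)-1,2,3,3a,4,5,8,8a-octahydroazulen-4-yl 4-(benzyloxy)benzoate
Product: 27 (1R,4R,5S,6S,8R,9S)-8,9-epoxy-4-hydroxydaucan-6-yl 4-(benzyloxy)benzoate (the 8α,9α-epoxide of 26: epoxide oxygen on the face of H-5, C8 methyl on the face of the C1 methyl)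
Conditions: mCPBA, NaHCO3, CH2Cl2, 0 °C
Reagents that add atoms: 3-chloroperbenzoic acid, OOC(=O)c1cccc(Cl)c1
Why: Prilezhaev epoxidation; in the cycloheptene chair the axial C1 methyl is 1,3 to C9 and screens the β face, so the peracid should add to the α face, as with alkenes flanking an angular methyl in fused ring systems.

Step 18
Reactants: 27 (1R,4R,5S,6S,8R,9S)-8,9-epoxy-4-hydroxydaucan-6-yl 4-(benzyloxy)benzoate
Product: 28 (3R,3aS,4S,6S,7S,8aR)-3,6,7-trihydroxy-6,8a-dimethyl-3-(propan-2-yl)decahydroazulen-4-yl 4-(benzyloxy)benzoate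
Conditions: HClO4 (cat.), THF–H2O (3:1), 0 °C to rt
Reagents that add atoms: water, O
Why: Acid-catalysed epoxide hydrolysis: water attacks the protonated epoxide at tertiary C8 from the β face with inversion, while the epoxide oxygen stays on C9 (α), giving the 8β,9α trans-diol; attack at C9 from the β face is disfavoured electronically and by the C1 methyl.

Step 19
Reactants: 28 (3R,3aS,4S,6S,7S,8aR)-3,6,7-trihydroxy-6,8a-dimethyl-3-(propan-2-yl)decahydroazulen-4-yl 4-(benzyloxy)benzoate
Product: 29 (3R,3aS,4S,6S,7S,8aR)-3,6,7-trihydroxy-6,8a-dimethyl-3-(propan-2-yl)decahydroazulen-4-yl 4-hydroxybenzoate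
Conditions: H2 (1 atm), Pd/C (10 % palladium on carbon), EtOAc, rt
Reagents that add atoms: none
Why: Hydrogenolysis of the benzyl aryl ether; the aryl ester and the three alcohols are not affected and no alkene remains.

## Compound list

1 | 3-methylcyclopent-2-en-1-one | CC1=CC(=O)CC1 | starting material
2 | ethynyl(trimethyl)silane | C#C[Si](C)(C)C | starting material
3 | (3S)-3-methyl-3-[1-(trimethylsilyl)ethenyl]cyclopentan-1-one | C=C([Si](C)(C)C)[C@]1(C)CC(=O)CC1 | intermediate
4 | (3S)-3-ethenyl-3-methylcyclopentan-1-one | C=C[C@]1(C)CC(=O)CC1 | intermediate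
5 | (7S)-7-ethenyl-7-methyl-1,4-dioxaspiro[4.4]nonane | C=C[C@]1(C)CC2(CC1)OCCO2 | intermediate
6 | 9-{2-[(7S)-7-methyl-1,4-dioxaspiro[4.4]nonan-7-yl]ethyl}-9-borabicyclo[3.3.1]nonane | C1CC2CCCC(C1)B2CC[C@]3(C)CC4(CC3)OCCO4 | intermediate
7 | 2-[(7R)-7-methyl-1,4-dioxaspiro[4.4]nonan-7-yl]ethan-1-ol | OCC[C@]1(C)CC2(CC1)OCCO2 | intermediate
8 | (7S)-7-(2-bromoethyl)-7-methyl-1,4-dioxaspiro[4.4]nonane | BrCC[C@]1(C)CC2(CC1)OCCO2 | intermediate
9 | 3-methyl-2-oxobutanoic acid | CC(C)C(=O)C(=O)O | starting material
10 | tert-butyl 3-methyl-2-oxobutanoate | CC(C)C(=O)C(=O)OC(C)(C)C | intermediate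
11 | bromo{2-[(7S)-7-methyl-1,4-dioxaspiro[4.4]nonan-7-yl]ethyl}magnesium | Br[Mg]CC[C@]1(C)CC2(CC1)OCCO2 | intermediate
12 | tert-butyl 2-hydroxy-4-[(7S)-7-methyl-1,4-dioxaspiro[4.4]nonan-7-yl]-2-(propan-2-yl)butanoate (both C2 epimers) | CC(C)C(O)(C(=O)OC(C)(C)C)CC[C@]1(C)CC2(CC1)OCCO2 | intermediate
13 | tert-butyl 2-hydroxy-4-[(1S)-1-methyl-3-oxocyclopentyl]-2-(propan-2-yl)butanoate | CC(C)C(O)(C(=O)OC(C)(C)C)CC[C@]1(C)CC(=O)CC1 | intermediate
14 | tert-butyl 4-{(1S)-1-methyl-3-[(trimethylsilyl)oxy]cyclopent-3-en-1-yl}-2-(propan-2-yl)-2-[(trimethylsilyl)oxy]butanoate | CC(C)C(O[Si](C)(C)C)(C(=O)OC(C)(C)C)CC[C@]1(C)CC(O[Si](C)(C)C)=CC1 | intermediate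
15 | tert-butyl 4-{(1S)-1-methyl-3-oxo-4-[(trimethylsilyl)oxy]cyclopentyl}-2-(propan-2-yl)-2-[(trimethylsilyl)oxy]butanoate | CC(C)C(O[Si](C)(C)C)(C(=O)OC(C)(C)C)CC[C@]1(C)CC(=O)C(O[Si](C)(C)C)C1 | intermediate
16 | bromo(prop-1-en-2-yl)magnesium | CC(=C)[Mg]Br | starting material
17 | bromomagnesium alkoxide of tert-butyl 4-{(1S)-3-hydroxy-1-methyl-3-(prop-1-en-2-yl)-4-[(trimethylsilyl)oxy]cyclopentyl}-2-(propan-2-yl)-2-[(trimethylsilyl)oxy]butanoate | CC(C)C(O[Si](C)(C)C)(C(=O)OC(C)(C)C)CC[C@]1(C)CC(O[Mg]Br)(C(C)=C)C(O[Si](C)(C)C)C1 | intermediate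
18 | tert-butyl 4-[(1S)-3,4-dihydroxy-1-methyl-3-(prop-1-en-2-yl)cyclopentyl]-2-hydroxy-2-(propan-2-yl)butanoate | CC(C)C(O)(C(=O)OC(C)(C)C)CC[C@]1(C)CC(O)(C(C)=C)C(O)C1 | intermediate
19 | tert-butyl (5S)-2-hydroxy-5,8-dimethyl-7-oxo-5-(2-oxoethyl)-2-(propan-2-yl)non-8-enoate | CC(C)C(O)(C(=O)OC(C)(C)C)CC[C@](C)(CC(=O)C(C)=C)CC=O | intermediate
20 | 4-(benzyloxy)benzoyl chloride | O=C(Cl)c1ccc(OCc2ccccc2)cc1 | starting material
21 | tert-butyl (5R)-5-[(E)-2-{[4-(benzyloxy)benzoyl]oxy}ethenyl]-2-hydroxy-5,8-dimethyl-7-oxo-2-(propan-2-yl)non-8-enoate | CC(C)C(O)(C(=O)OC(C)(C)C)CC[C@](C)(CC(=O)C(C)=C)/C=C/OC(=O)c1ccc(OCc2ccccc2)cc1 | intermediate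
22 | (5R)-5-[(E)-2-{[4-(benzyloxy)benzoyl]oxy}ethenyl]-2-hydroxy-5,8-dimethyl-7-oxo-2-(propan-2-yl)non-8-enoic acid | CC(C)C(O)(C(=O)O)CC[C@](C)(CC(=O)C(C)=C)/C=C/OC(=O)c1ccc(OCc2ccccc2)cc1 | intermediate
23 | (3R,3aS,4S,6R,8aR)-3-hydroxy-6,8a-dimethyl-7-oxo-3-(propan-2-yl)decahydroazulen-4-yl 4-(benzyloxy)benzoate | CC(C)[C@]1(O)CC[C@]2(C)CC(=O)[C@H](C)C[C@H](OC(=O)c3ccc(OCc4ccccc4)cc3)[C@H]21 | intermediate
24 | (3R,3aS,4S,8aR)-6,8a-dimethyl-3-(propan-2-yl)-3,7-bis[(trimethylsilyl)oxy]-1,2,3,3a,4,5,8,8a-octahydroazulen-4-yl 4-(benzyloxy)benzoate | CC(C)[C@]1(O[Si](C)(C)C)CC[C@]2(C)CC(O[Si](C)(C)C)=C(C)C[C@H](OC(=O)c3ccc(OCc4ccccc4)cc3)[C@H]21 | intermediate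
25 | (3R,3aS,4S,8aR)-3-hydroxy-6,8a-dimethyl-3-(propan-2-yl)-7-[(trifluoromethanesulfonyl)oxy]-1,2,3,3a,4,5,8,8a-octahydroazulen-4-yl 4-(benzyloxy)benzoate | CC(C)[C@]1(O)CC[C@]2(C)CC(OS(=O)(=O)C(F)(F)F)=C(C)C[C@H](OC(=O)c3ccc(OCc4ccccc4)cc3)[C@H]21 | intermediate
26 | (3R,3aS,4S,8aR)-3-hydroxy-6,8a-dimethyl-3-(propan-2-yl)-1,2,3,3a,4,5,8,8a-octahydroazulen-4-yl 4-(benzyloxy)benzoate | CC(C)[C@]1(O)CC[C@]2(C)CC=C(C)C[C@H](OC(=O)c3ccc(OCc4ccccc4)cc3)[C@H]21 | intermediate
27 | (1R,4R,5S,6S,8R,9S)-8,9-epoxy-4-hydroxydaucan-6-yl 4-(benzyloxy)benzoate (8α,9α-epoxide of 26) | CC(C)[C@]1(O)CC[C@]2(C)C[C@@H]3O[C@]3(C)C[C@H](OC(=O)c4ccc(OCc5ccccc5)cc4)[C@H]21 | intermediate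
28 | (3R,3aS,4S,6S,7S,8aR)-3,6,7-trihydroxy-6,8a-dimethyl-3-(propan-2-yl)decahydroazulen-4-yl 4-(benzyloxy)benzoate | CC(C)[C@]1(O)CC[C@]2(C)C[C@H](O)[C@@](C)(O)C[C@H](OC(=O)c3ccc(OCc4ccccc4)cc3)[C@H]21 | intermediate
29 | (3R,3aS,4S,6S,7S,8aR)-3,6,7-trihydroxy-6,8a-dimethyl-3-(propan-2-yl)decahydroazulen-4-yl 4-hydroxybenzoate | CC(C)[C@]1(O)CC[C@]2(C)C[C@H](O)[C@@](C)(O)C[C@H](OC(=O)c3ccc(O)cc3)[C@H]21 | target

## Step count and least certain steps

Total: 19 steps. Longest linear sequence: 18 steps (1–5 and 7–19); step 6 prepares keto ester 10.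

**Step 14 (key step, proposed new method).** Three things are most likely to go wrong:
- the C6 radical is quenched (hydrogen abstraction from solvent or reduction) before the slow 7-endo closure;
- the C4 radical adds intermolecularly to the enone of a second molecule;
- facial discrimination in the 5-exo closure is poor, because CH3 and CH2COR on C1 differ little and the C4 configuration rests on a soft steric and hydrogen-bond preference.

Fallback (known chemistry, from 22 back to 23). Acid 22 is coupled with 2-mercaptopyridine N-oxide and a carbodiimide to the thiohydroxamate ester F1. Visible-light irradiation of F1 at about 0.02 M starts a Barton decarboxylation chain in which the C4 radical closes the cyclopentane and the C6 radical is captured by pyridylthio group transfer, giving the α-acyloxy pyridyl sulfide F2 as an isolable compound. Slow addition of Bu3SnH and AIBN to F2 in refluxing benzene at high dilution regenerates the C6 radical with a lifetime set by the tin hydride concentration, and 7-endo closure onto the isopropenyl ketone gives 23. The two ring closures are thereby separated, and the diastereomers from the first closure can be sorted at F2. If the stereochemical outcome at C4 is the failure, this fallback does not cure it.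

**Step 12.** The aldehyde enolate may add intramolecularly to the isopropenyl ketone (six-membered Michael closure) instead of being acylated, and some Z enol ester may form.

Fallback (from 13 back to 21). The silyl enol ether 14 made from 13 is ozonised (O3, CH2Cl2, −78 °C; Me2S) to the acid–aldehyde F3, which carries no Michael acceptor. Enol acylation with 20 (Et3N, DMAP; the mixed anhydride is hydrolysed on work-up) gives the enol ester acid F4. Oxalyl chloride with catalytic DMF gives the acid chloride F5, and Stille acylation with tributyl(prop-1-en-2-yl)stannane and PdCl2(PPh3)2 installs the isopropenyl ketone, giving 21. The enone is thus introduced only after the enol ester exists.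

**Step 15.** Enolisation may go partly toward C10. The free enolate released by fluoride may also attack the neighbouring aryl ester, or O-4 may pick up the acyl group, before triflation.

Fallback (from 24 back to 26, no enolate). Hydroboration of silyl enol ether 24 with BH3·THF puts boron on C8 and hydrogen on C9, giving the β-silyloxy alkylborane F6. BF3·OEt2 then induces anti-elimination of boron and silyloxy to alkene 26, with the O-4 silyl ether lost on acidic work-up. This is the known ketone-to-alkene conversion through hydroboration–elimination of a silyl enol ether.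

**Step 17 (with step 18).** The peracid may attack 26 from the β face, or the epoxide may rearrange under acid instead of being hydrolysed.

Fallback (from 24 back to 28). Rubottom oxidation of 24 (mCPBA, NaHCO3, then mild acid) gives the 8β-hydroxy ketone F7, and Me4NBH(OAc)3 delivers hydride to C9 from the face of O-8, giving the trans-diol 28. This sequence needs the oxidant on the β face, whereas epoxidation of 26 needs it on the α face, so whichever face the ring system prefers, one of the two sequences should lead to 28.

## Further compounds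

F1 | step 14 | 2-sulfanylidenepyridin-1(2H)-yl (5R)-5-[(E)-2-{[4-(benzyloxy)benzoyl]oxy}ethenyl]-2-hydroxy-5,8-dimethyl-7-oxo-2-(propan-2-yl)non-8-enoate | CC(C)C(O)(C(=O)ON1C=CC=CC1=S)CC[C@](C)(CC(=O)C(C)=C)/C=C/OC(=O)c1ccc(OCc2ccccc2)cc1
F2 | step 14 | [(1R,2R,5R)-2-hydroxy-5-methyl-5-(3-methyl-2-oxobut-3-en-1-yl)-2-(propan-2-yl)cyclopentyl](pyridin-2-ylsulfanyl)methyl 4-(benzyloxy)benzoate | CC(C)[C@]1(O)CC[C@](C)(CC(=O)C(C)=C)[C@H]1C(Sc1ccccn1)OC(=O)c1ccc(OCc2ccccc2)cc1
F3 | step 12 | (3S)-7-tert-butoxy-6-hydroxy-3-methyl-7-oxo-3-(2-oxoethyl)-6-(propan-2-yl)heptanoic acid | CC(C)C(O)(C(=O)OC(C)(C)C)CC[C@](C)(CC(=O)O)CC=O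
F4 | step 12 | (3R)-3-[(E)-2-{[4-(benzyloxy)benzoyl]oxy}ethenyl]-7-tert-butoxy-6-hydroxy-3-methyl-7-oxo-6-(propan-2-yl)heptanoic acid | CC(C)C(O)(C(=O)OC(C)(C)C)CC[C@](C)(CC(=O)O)/C=C/OC(=O)c1ccc(OCc2ccccc2)cc1
F5 | step 12 | tert-butyl (5R)-5-[(E)-2-{[4-(benzyloxy)benzoyl]oxy}ethenyl]-7-chloro-2-hydroxy-5-methyl-7-oxo-2-(propan-2-yl)heptanoate | CC(C)C(O)(C(=O)OC(C)(C)C)CC[C@](C)(CC(=O)Cl)/C=C/OC(=O)c1ccc(OCc2ccccc2)cc1
F6 | step 15 | 8α-boranyl-4β,9β-bis[(trimethylsilyl)oxy]daucan-6α-yl 4-(benzyloxy)benzoate (boron on C8 and hydrogen on C9 added to the α face of 24) | CC(C)[C@]1(O[Si](C)(C)C)CC[C@]2(C)C[C@@H](O[Si](C)(C)C)[C@](C)(B)C[C@H](OC(=O)c3ccc(OCc4ccccc4)cc3)[C@H]21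
F7 | step 17 | (3R,3aS,4S,6S,8aR)-3,6-dihydroxy-6,8a-dimethyl-7-oxo-3-(propan-2-yl)decahydroazulen-4-yl 4-(benzyloxy)benzoate | CC(C)[C@]1(O)CC[C@]2(C)CC(=O)[C@@](C)(O)C[C@H](OC(=O)c3ccc(OCc4ccccc4)cc3)[C@H]21
A1 | alternative 1 | 7-methyl-6-(5-methylideneoxolan-2-yl)-1,4-dioxaspiro[4.4]non-6-ene (single enantiomer at the oxolane carbon; its configuration, which would relay to C1, is left open) | C=C1CCC(O1)C1=C(C)CCC12OCCO2
A2 | alternative 1 | (8aR)-8a-methyl-1,2,5,6,8,8a-hexahydrospiro[azulene-3,2'-[1,3]dioxolan]-7-one | O1CCOC12CC[C@]3(C)CC(=O)CCC=C23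
A3 | alternative 2 | 6-[(3R)-3-hydroxy-2,6-dimethylhept-6-en-3-yl]-3-methyl-5-oxo-5,6-dihydro-2H-pyran-2-yl acetate | CC(C)[C@](O)(CCC(C)=C)C1OC(OC(C)=O)C(C)=CC1=O
A4 | alternative 2 | 3-hydroxy-6,8a-dimethyl-3-(propan-2-yl)-1,2,3,7,8,8a-hexahydro-3a,7-epoxyazulen-4-one (C5–O–C9 bridged; stereochemistry as in the SMILES) | CC(C)[C@]1(O)CC[C@]2(C)C[C@@H]3O[C@@]21C(=O)C=C3C
A5 | alternative 3 | 1-diazo-4-(4-methylphenyl)butan-2-one | [N-]=[N+]=CC(=O)CCc1ccc(C)cc1
A6 | alternative 3 | 6-methyl-3,4-dihydroazulen-1(2H)-one | O=C1CCC2=C1C=CC(C)=CC2
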